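**Retrosynthetic overview**

1. The target is a melampolide. Its ring-cis C1=C10 olefin (carrying the C14 ester) and ring-trans C4=C5 olefin flank C2–C3. They are the two ends of the hexatriene that conrotatory 6π opening of a cis-fused cyclohexa-1,3-diene (C1=C2–C3=C4, ring A) gives when the ring-fusion bond C5–C10 is cut, so rings A and B merge into the ten-membered ring.
2. After the opening: diimide removes the surplus cis C2=C3 olefin, then α-methylenation of the 6α,12-lactone, desilylation and 8-O-methacrylation.
3. The hexalin comes from a cis-decalin by C7 alkylation, O8-directed reduction at C6, trans-lactonisation (which locks ring B in the chair that fixes the diene helicity) and ring A ketone → enone → dienyl triflate → diene.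
4. The decalin comes from a Diels–Alder reaction of 2-silyloxypenta-1,3-diene with a shikimate-derived 5-silyloxy-3-oxocyclohexenecarboxylate (the C6 ketone steers regiochemistry, the C8 oxygen the face).
5. Ring order: ring B (shikimic acid) → ring A (Diels–Alder) → γ-lactone → ten-membered ring (by fusion-bond cleavage).

Key step: step 18

Remark on conventions: germacrane numbering is used for all bicyclic compounds. C5–C10 are ring B (the shikimate carbons), C1–C4 come from the diene, C11–C13 are the lactone side chain on C7, C14 is the ester carbon on C10 and C15 the methyl on C4. α is the face of O6; β is the face of O8, of the C7 side chain, of H5 and of the C10 ester.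

Remark on choices: the acetate unit is brought in as its tert-butyl ester so that it cannot lactonise onto the cis C8 hydroxyl. The C8 silyl group of the photo-precursor is triisopropylsilyl (TIPS), which survives the acid lactonisation. The C4 configuration of the Diels–Alder adduct is of no consequence because C4 becomes sp2 in step 15.

**Route**

Step 1
Reactants: 1 shikimic acid
Product: 2 methyl shikimate
Conditions: MeOH, CSA (cat.), reflux
Reagents that add atoms: methanol, CO
Why: Fischer esterification of the conjugated acid; the three carbinol centres are not touched.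

Step 2
Reactants: 2 methyl shikimate
Product: 3 methyl 3,5-bis-O-TBS-shikimate
Conditions: TBSCl (2.2 equiv), imidazole, DMF, 0 °C to rt
Reagents that add atoms: tert-butyldimethylsilyl chloride, CC(C)(C)[Si](C)(C)Cl
Why: Regioselective silylation; the C4 hydroxyl is flanked by both others and is the most hindered, so it should stay free.

Step 3
Reactants: 3 methyl 3,5-bis-O-TBS-shikimate
Product: 4 4-O-(imidazol-1-ylthiocarbonyl) derivative of 3
Conditions: 1,1'-thiocarbonyldiimidazole, DMAP (cat.), ClCH2CH2Cl, 70 °C
Reagents that add atoms: 1,1'-thiocarbonyldiimidazole, S=C(n1ccnc1)n1ccnc1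
Why: Thioacylation of the remaining secondary alcohol gives the radical-labile thiocarbamate, the first half of a Barton–McCombie deoxygenation.

Step 4
Reactants: 4 thiocarbamate
Product: 5 methyl 4-deoxy-3,5-bis-O-TBS-shikimate
Conditions: Bu3SnH, AIBN (cat.), PhMe, 100 °C
Reagents that add atoms: none
Why: Barton–McCombie deoxygenation: the stannyl radical adds to C=S, the C4–O bond fragments and the secondary radical takes hydrogen from Bu3SnH; C3 and C5 keep the configuration of shikimic acid.

Step 5
Reactants: 5 methyl 4-deoxy-3,5-bis-O-TBS-shikimate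
Product: 6 methyl 4-deoxyshikimate (3,5-trans diol)
Conditions: 48% aq. HF, MeCN, 0 °C to rt
Reagents that add atoms: none
Why: Acidic fluoride cleavage of both silyl ethers; no stereocenter is touched.

Step 6
Reactants: 6 methyl 4-deoxyshikimate
Product: 7 methyl (5R)-5-hydroxy-3-oxocyclohex-1-ene-1-carboxylate
Conditions: MnO2 (excess), CH2Cl2, rt
Reagents that add atoms: none
Why: MnO2 oxidises only the allylic C3 carbinol; the C5 carbinol (the later C8) is untouched.

Step 7
Reactants: 7 hydroxy enone
Product: 8 methyl (5R)-5-(tert-butyldimethylsilyloxy)-3-oxocyclohex-1-ene-1-carboxylate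
Conditions: TBSOTf, 2,6-lutidine, CH2Cl2, −78 °C
Reagents that add atoms: tert-butyldimethylsilyl triflate, CC(C)(C)[Si](C)(C)OS(=O)(=O)C(F)(F)F
Why: Low-temperature silylation with a hindered base protects the β-hydroxy ketone without β-elimination towards the phenol.

Step 8
Reactants: 9 (E)-pent-3-en-2-one
Product: 10 (E)-2-(tert-butyldimethylsilyloxy)penta-1,3-diene
Conditions: TBSOTf, Et3N, Et2O, 0 °C
Reagents that add atoms: tert-butyldimethylsilyl triflate, CC(C)(C)[Si](C)(C)OS(=O)(=O)C(F)(F)F
Why: Soft enolisation at the methyl ketone and O-silylation give the cross-conjugated 2-silyloxydiene with the E olefin unchanged.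

Step 9
Reactants: 8 silyloxy enone ester; 10 silyloxydiene
Product: 11 cis-fused decalin with C6 ketone, 8β-OTBS, 10β-CO2Me, 5β-H, ring A 2-OTBS enol ether (C2=C3) and 4-methyl
Conditions: PhMe, 80 °C, sealed tube
Reagents that add atoms: none
Why: Normal-demand Diels–Alder reaction of the doubly activated enone ester: the C6 ketone steers regiochemistry (CH2 terminus to C10, CHMe terminus to C5), suprafacial addition gives the cis fusion, and the diene adds to the α face anti to the C8 silyloxy group (axial attack at C10 trans to the 5-substituent of the cyclohexenone), which sets C10 (ester β) and C5 (H β).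

Step 10
Reactants: 11 Diels–Alder adduct; 12 tert-butyl bromoacetate
Product: 13 7β-(tert-butoxycarbonylmethyl) ketone
Conditions: LiN(i-Pr)2, THF, −78 °C; then 12, DMPU, −78 to −40 °C
Reagents that add atoms: none
Why: Kinetic deprotonation at the C7 methylene (not the C5 methine) and SN2 alkylation of the lithium enolate; the electrophile should enter axially on the convex β face, antiperiplanar to the pseudoaxial C8–H in the half-chair that keeps the C8 silyloxy group and the C10 ester pseudoequatorial (the α approach needs a twist-boat or the half-chair with C4, the silyloxy group and the ester all axial), which sets C7 with the side chain β.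

Step 11
Reactants: 13 alkylated ketone
Product: 14 2,6-diketone with free 8β-hydroxyl and 7β-CH2CO2t-Bu
Conditions: 48% aq. HF, MeCN, 0 °C to rt
Reagents that add atoms: none
Why: Aqueous HF hydrolyses the silyl enol ether to the ring A ketone and cleaves the C8 silyl ether, while the tert-butyl ester survives and is too hindered to lactonise onto the freed cis hydroxyl.

Step 12
Reactants: 14 hydroxy diketone
Product: 15 6α,8β-diol (ring A ketone retained)
Conditions: Me4NBH(OAc)3, MeCN–AcOH (1:1), −30 °C
Reagents that add atoms: none
Why: Evans–Saksena reduction: the C8 hydroxyl exchanges onto boron and delivers hydride intramolecularly to the β face of the C6 carbonyl, which gives the anti 1,3-diol (6α-OH); the ring A ketone has no neighbouring hydroxyl and is not reduced.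

Step 13
Reactants: 15 diol
Product: 16 6α-hydroxy 8β-O-TIPS ether
Conditions: TIPSOTf (1.05 equiv), 2,6-lutidine, CH2Cl2, −78 °C
Reagents that add atoms: triisopropylsilyl triflate, CC(C)[Si](OS(=O)(=O)C(F)(F)F)(C(C)C)C(C)C
Why: Regioselective silylation; the C8 hydroxyl has a methylene neighbour (C9) whereas the C6 hydroxyl lies between two methine carbons (C5 and C7), so one equivalent of the bulky silyl triflate should go to O8.

Step 14
Reactants: 16 hydroxy tert-butyl ester
Product: 18 trans-fused 6α,12-lactone with ring A ketone, via hydroxy acid 17 (not isolated)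
Conditions: TFA, CH2Cl2, 0 °C to rt; then PPTS, PhMe, 60 °C
Reagents that add atoms: none
Why: Acidolysis of the tert-butyl ester and acid-catalysed lactonisation of the γ-hydroxy acid, for which only O6 is free; O6 (α) and the C7 side chain (β) are trans, so the trans-fused γ-lactone forms and locks ring B in the chair with the C10 ester, O8 and C4 axial.

Step 15
Reactants: 18 lactone ketone
Product: 19 ring A enone (C2=O, C3=C4)
Conditions: IBX, DMSO–PhF, 75 °C
Reagents that add atoms: none
Why: IBX dehydrogenation of the ketone through its enol; it can only run towards C3–C4 because C1 is attached to the quaternary C10, and it removes the C4 stereocenter.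

Step 16
Reactants: 19 enone
Product: 20 dienyl triflate (C1=C2(OTf)–C3=C4)
Conditions: KN(SiMe3)2, THF, −78 °C; then PhNTf2, −78 to 0 °C
Reagents that add atoms: N-phenylbis(trifluoromethanesulfonimide), O=S(=O)(N(c1ccccc1)S(=O)(=O)C(F)(F)F)C(F)(F)F
Why: Kinetic α′ deprotonation at C1 gives the cross-conjugated dienolate, which is O-triflated; the ketone α′ protons are more acidic than the lactone α protons, so a slight excess of base should suffice.

Step 17
Reactants: 20 dienyl triflate
Product: 21 cis-fused hexalin lactone (C1=C2–C3=C4 diene, 10β-CO2Me, 5β-H, 8β-OTIPS)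
Conditions: Pd(OAc)2 (cat.), PPh3, Bu3N, HCO2H, DMF, 60 °C
Reagents that add atoms: none
Why: Pd-catalysed formate reduction of an enol triflate (oxidative addition of zerovalent palladium, exchange of triflate for formate, loss of CO2 and C–H reductive elimination) leaves the homoannular diene.

Step 18
Reactants: 21 cis-fused hexalin lactone
Product: 22 cyclodeca-1(10),2,4-triene lactone (ring-cis C1=C10, cis C2=C3, ring-trans C4=C5)
Conditions: hν (254 nm, quartz), degassed Et2O–pentane, −78 °C, partial conversion; concentrated below −40 °C and used at once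
Reagents that add atoms: none
Why: Direct π,π* excitation of the homoannular diene triggers a conrotatory 6π electrocyclic ring opening in which the σ bond C5–C10 is cleaved and C1=C10 and C4=C5 are formed; the closest known reaction type is the photochemical opening of cis-fused hexalins and of eudesmane-type cyclohexa-1,3-dienes to cyclodeca-1,3,5-trienes. The ten-membered ring is not closed by bond formation: it arises when the fusion bond shared by rings A and B is cut, so the two six-membered rings merge. No stereocenter is created (C5 and C10 become sp2; C6, C7 and C8 are untouched). The selectivity needed is the sense of conrotation, and it is fixed by ground-state conformational control: the trans-lactone holds ring B in the chair with the C10 ester, O8 and C4 axial, which makes C9 and H5 pseudoaxial and CO2Me and C6 pseudoequatorial on ring A, and helicity-retaining opening turns pseudoaxial groups inward and pseudoequatorial groups outward. C9 inward gives the ring-cis C1=C10 with the ester outside, C6 outward gives the ring-trans C4=C5, and the central C2=C3 stays cis. Irradiation at −78 °C to partial conversion should keep thermal disrotatory re-closure and secondary photochemistry of the triene low.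

Step 19
Reactants: 22 triene lactone
Product: 23 cyclodeca-1(10),4-diene lactone
Conditions: KO2CN=NCO2K, AcOH, MeOH–CH2Cl2, −40 to −15 °C
Reagents that add atoms: none
Why: Diimide reduction (concerted syn transfer of H2): the strained cis-disubstituted C2=C3 olefin should react much faster than the trisubstituted C1=C10 enoate and C4=C5 olefins, and the low temperature keeps the triene from re-closing.

Step 20
Reactants: 23 diene lactone
Product: 26 α-methylene lactone TIPS ether, via Mannich base 24 (not isolated), via ammonium iodide 25 (not isolated)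
Conditions: LiN(i-Pr)2, THF, −78 °C; CH2=NMe2+ I−, −78 to 0 °C; then MeI, MeOH, rt; then aq. NaHCO3, CH2Cl2
Reagents that add atoms: dimethylmethyleneiminium iodide, C=[N+](C)C.[I-]
Why: α-Methylenation by Mannich reaction of the lactone lithium enolate, N-methylation and E1cB-type elimination of trimethylamine; the lactone α protons are removed in preference to the γ protons of the hindered enoate, and C11 becomes sp2.

Step 21
Reactants: 26 α-methylene lactone TIPS ether
Product: 27 8β-alcohol
Conditions: HF·pyridine, pyridine–THF, 0 °C to rt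
Reagents that add atoms: none
Why: Fluoride cleavage of the silyl ether under non-basic conditions, which avoids conjugate addition to the α-methylene lactone and translactonisation to O8.

Step 22
Reactants: 27 8β-alcohol
Product: 28 target, the 8β-methacrylate
Conditions: methacryloyl chloride, Et3N, DMAP (cat.), CH2Cl2, 0 °C
Reagents that add atoms: methacryloyl chloride, C=C(C)C(=O)Cl
Why: DMAP-catalysed acylation of the secondary alcohol with retention at C8.

**Compound list**

1 | shikimic acid | C1[C@H]([C@@H]([C@@H](C=C1C(=O)O)O)O)O | starting material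
2 | methyl shikimate | COC(=O)C1=C[C@@H](O)[C@@H](O)[C@H](O)C1 | intermediate
3 | methyl 3,5-bis-O-TBS-shikimate | COC(=O)C1=C[C@@H](O[Si](C)(C)C(C)(C)C)[C@@H](O)[C@H](O[Si](C)(C)C(C)(C)C)C1 | intermediate
4 | methyl 3,5-bis-O-TBS-4-O-(imidazol-1-ylthiocarbonyl)shikimate | COC(=O)C1=C[C@@H](O[Si](C)(C)C(C)(C)C)[C@@H](OC(=S)n2ccnc2)[C@H](O[Si](C)(C)C(C)(C)C)C1 | intermediate
5 | methyl 4-deoxy-3,5-bis-O-TBS-shikimate | COC(=O)C1=C[C@@H](O[Si](C)(C)C(C)(C)C)C[C@H](O[Si](C)(C)C(C)(C)C)C1 | intermediate
6 | methyl 4-deoxyshikimate | COC(=O)C1=C[C@@H](O)C[C@H](O)C1 | intermediate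
7 | methyl (5R)-5-hydroxy-3-oxocyclohex-1-ene-1-carboxylate | COC(=O)C1=CC(=O)C[C@H](O)C1 | intermediate
8 | methyl (5R)-5-(tert-butyldimethylsilyloxy)-3-oxocyclohex-1-ene-1-carboxylate | COC(=O)C1=CC(=O)C[C@H](O[Si](C)(C)C(C)(C)C)C1 | intermediate
9 | (E)-pent-3-en-2-one | C/C=C/C(C)=O | starting material
10 | (E)-2-(tert-butyldimethylsilyloxy)penta-1,3-diene | C=C(O[Si](C)(C)C(C)(C)C)/C=C/C | intermediate
11 | cis-decalin Diels–Alder adduct (C6 ketone, 8β-OTBS, 10β-CO2Me, 5β-H, 2-OTBS enol ether, 4-methyl cis to C6) | COC(=O)[C@]12CC(O[Si](C)(C)C(C)(C)C)=C[C@@H](C)[C@H]1C(=O)C[C@H](O[Si](C)(C)C(C)(C)C)C2 | intermediate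
12 | tert-butyl bromoacetate | CC(C)(C)OC(=O)CBr | starting material
13 | 7β-(tert-butoxycarbonylmethyl) derivative of 11 | COC(=O)[C@]12CC(O[Si](C)(C)C(C)(C)C)=C[C@@H](C)[C@H]1C(=O)[C@H](CC(=O)OC(C)(C)C)[C@H](O[Si](C)(C)C(C)(C)C)C2 | intermediate
14 | 2,6-diketone, 8β-hydroxy, 7β-CH2CO2t-Bu | COC(=O)[C@]12CC(=O)C[C@@H](C)[C@H]1C(=O)[C@H](CC(=O)OC(C)(C)C)[C@H](O)C2 | intermediate
15 | 6α,8β-diol, ring A 2-ketone | COC(=O)[C@]12CC(=O)C[C@@H](C)[C@H]1[C@@H](O)[C@H](CC(=O)OC(C)(C)C)[C@H](O)C2 | intermediate
16 | 6α-hydroxy 8β-O-TIPS tert-butyl ester | COC(=O)[C@]12CC(=O)C[C@@H](C)[C@H]1[C@@H](O)[C@H](CC(=O)OC(C)(C)C)[C@H](O[Si](C(C)C)(C(C)C)C(C)C)C2 | intermediate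
17 | 6α-hydroxy 8β-O-TIPS carboxylic acid | COC(=O)[C@]12CC(=O)C[C@@H](C)[C@H]1[C@@H](O)[C@H](CC(=O)O)[C@H](O[Si](C(C)C)(C(C)C)C(C)C)C2 | intermediate (not isolated)
18 | trans-fused 6α,12-lactone, ring A 2-ketone, 8β-OTIPS | COC(=O)[C@]12CC(=O)C[C@@H](C)[C@H]1[C@H]3OC(=O)C[C@@H]3[C@H](O[Si](C(C)C)(C(C)C)C(C)C)C2 | intermediate
19 | ring A enone lactone (C2=O, C3=C4) | COC(=O)[C@]12CC(=O)C=C(C)[C@H]1[C@H]3OC(=O)C[C@@H]3[C@H](O[Si](C(C)C)(C(C)C)C(C)C)C2 | intermediate
20 | dienyl triflate lactone | COC(=O)[C@]12C=C(OS(=O)(=O)C(F)(F)F)C=C(C)[C@H]1[C@H]3OC(=O)C[C@@H]3[C@H](O[Si](C(C)C)(C(C)C)C(C)C)C2 | intermediate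
21 | cis-fused hexalin lactone with angular C10 ester (photo-precursor) | COC(=O)[C@]12C=CC=C(C)[C@H]1[C@H]3OC(=O)C[C@@H]3[C@H](O[Si](C(C)C)(C(C)C)C(C)C)C2 | intermediate
22 | cyclodeca-1(10),2,4-triene lactone | CC(C)[Si](C(C)C)(C(C)C)O[C@@H]1C/C(C(=O)OC)=C\C=C/C(C)=C/[C@H]2OC(=O)C[C@@H]21 | intermediate
23 | cyclodeca-1(10),4-diene lactone | CC(C)[Si](C(C)C)(C(C)C)O[C@@H]1C/C(C(=O)OC)=C\CC/C(C)=C/[C@H]2OC(=O)C[C@@H]21 | intermediate
24 | 11-(dimethylaminomethyl) lactone (C11 epimers) | CC(C)[Si](C(C)C)(C(C)C)O[C@@H]1C/C(C(=O)OC)=C\CC/C(C)=C/[C@H]2OC(=O)C(CN(C)C)[C@@H]21 | intermediate (not isolated)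
25 | 11-(trimethylammoniomethyl) lactone iodide | CC(C)[Si](C(C)C)(C(C)C)O[C@@H]1C/C(C(=O)OC)=C\CC/C(C)=C/[C@H]2OC(=O)C(C[N+](C)(C)C)[C@@H]21.[I-] | intermediate (not isolated)
26 | α-methylene lactone 8β-O-TIPS ether | CC(C)[Si](C(C)C)(C(C)C)O[C@@H]1C/C(C(=O)OC)=C\CC/C(C)=C/[C@H]2OC(=O)C(=C)[C@@H]21 | intermediate
27 | α-methylene lactone 8β-alcohol | O[C@@H]1C/C(C(=O)OC)=C\CC/C(C)=C/[C@H]2OC(=O)C(=C)[C@@H]21 | intermediate
28 | CNP0317149.1 (8β-methacryloyloxy melampolide methyl ester) | C=C(C)C(=O)O[C@@H]1C/C(C(=O)OC)=C\CC/C(C)=C/[C@H]2OC(=O)C(=C)[C@@H]21 | target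

**Count**

Total steps: 22. Longest linear sequence: 21 steps (steps 1–7 and 9–22, from shikimic acid).

**Three steps most likely to fail**

Step 18. The diene may lose control over the sense of conrotation if repulsion between the syn-axial C8 silyloxy group and the C10 ester pushes ring B out of the lactone-locked chair; on long irradiation the triene can also re-close or scramble its olefin geometry. The fallback changes the control element from a silyl-protected to a hydrogen-bond-locked substrate. It sets out from 21: HF·pyridine gives the 8β-hydroxy hexalin lactone F1, whose hydroxyl can hydrogen-bond to the C14 ester carbonyl across the two axial positions and so holds the chair without steric strain. Irradiation as in step 18 gives the 8β-hydroxy triene lactone F2, and diimide as in step 19 gives the 8β-hydroxy diene lactone F3. Silylation with TIPSOTf and 2,6-lutidine returns to 23.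

Step 10. Facial selectivity at C7 may be poor (attack from the α face, anti to the neighbouring silyloxy group), and the kinetically formed axial product may epimerise. The fallback sets C7 by hydrogen delivery instead of carbon delivery. It sets out from 11: the lithium enolate (LiN(i-Pr)2, THF, −78 °C) is added to tert-butyl glyoxylate to give the aldol adduct F4, which is dehydrated with methyl N-(triethylammoniosulfonyl)carbamate to the (E)-alkylidene keto ester F5. Aqueous HF gives the alkylidene hydroxy diketone F6, Me4NBH(OAc)3 the alkylidene 6α,8β-diol F7, and TIPSOTf the alkylidene 8β-O-TIPS ether F8. Hydroxyl-directed hydrogenation of F8 (H2, [Ir(cod)(PCy3)(py)]PF6, CH2Cl2) should deliver hydrogen to C7 on the face of the 6α hydroxyl, which puts the side chain β and gives 16, where the route is rejoined.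

Step 19. Thermal re-closure or isomerisation of the triene may outrun hydrogen transfer from diimide at low temperature, or a second olefin may be reduced. The fallback replaces the stoichiometric transfer reagent by a surface-catalysed hydrogenation without handling of the triene. It sets out from 21: step 18 is run in methanol at −20 °C and the cold photolysate is stirred at once under H2 (1 atm) over skeletal Ni (W-2 type) at −20 °C, which should take the least hindered cis-disubstituted olefin. Recovered 21 is recycled and the sequence comes back at 23; no new compound is made.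

**Further compounds**

F1 | step 18 | 8β-hydroxy cis-fused hexalin lactone | COC(=O)[C@]12C=CC=C(C)[C@H]1[C@H]3OC(=O)C[C@@H]3[C@H](O)C2
F2 | step 18 | 8β-hydroxy cyclodeca-1(10),2,4-triene lactone | O[C@@H]1C/C(C(=O)OC)=C\C=C/C(C)=C/[C@H]2OC(=O)C[C@@H]21
F3 | step 18 | 8β-hydroxy cyclodeca-1(10),4-diene lactone | O[C@@H]1C/C(C(=O)OC)=C\CC/C(C)=C/[C@H]2OC(=O)C[C@@H]21
F4 | step 10 | C7 aldol adduct of 11 with tert-butyl glyoxylate (mixture at C7 and the carbinol carbon) | COC(=O)[C@]12CC(O[Si](C)(C)C(C)(C)C)=C[C@@H](C)[C@H]1C(=O)C(C(O)C(=O)OC(C)(C)C)[C@H](O[Si](C)(C)C(C)(C)C)C2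
F5 | step 10 | (E)-7(11)-alkylidene keto ester, bis-silyl | COC(=O)[C@]12CC(O[Si](C)(C)C(C)(C)C)=C[C@@H](C)[C@H]1C(=O)/C(=C/C(=O)OC(C)(C)C)[C@H](O[Si](C)(C)C(C)(C)C)C2
F6 | step 10 | alkylidene 2,6-diketone 8β-alcohol | COC(=O)[C@]12CC(=O)C[C@@H](C)[C@H]1C(=O)/C(=C/C(=O)OC(C)(C)C)[C@H](O)C2
F7 | step 10 | alkylidene 6α,8β-diol | COC(=O)[C@]12CC(=O)C[C@@H](C)[C@H]1[C@@H](O)/C(=C/C(=O)OC(C)(C)C)[C@H](O)C2
F8 | step 10 | alkylidene 6α-hydroxy 8β-O-TIPS ether | COC(=O)[C@]12CC(=O)C[C@@H](C)[C@H]1[C@@H](O)/C(=C/C(=O)OC(C)(C)C)[C@H](O[Si](C(C)C)(C(C)C)C(C)C)C2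
F0 | step 19 | none | none
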